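**Plan**

- Retrosynthetic cuts: the C3 dioxolane back to the ketone; a temporary carboxyl on C11 (removed by hydrodecarboxylation); the C9–C11 bond by an Ireland–Claisen shift, back to the C7 ester of a 7-hydroxy-8-methyl-Δ8 decalin with (coumarin-7-yloxy)acetic acid; then C7–O (allylic hydroxylation), C8–C12 and C8=C9 (alkylative Shapiro reaction on a C9 ketone), and the C4 methyls and H5, back to (R)-Wieland–Miescher ketone.
- Forward order: both carbocycles are present from the start; ring A is finished first (C4 gem-dimethyl, trans fusion, C3 ketal), ring B is then turned into the Δ8 7-ol, the coumarin acid is tethered at O7, the tether is contracted onto C9, and the carboxyl and ketal are removed last.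
- Enabling feature: ring B of the target holds the homoallylic ether array C7=C8–C9–C11–O, so C9 is the far terminus of the allyl unit C7–C8=C9; with a carboxyl placed on C11, the C9–C11 bond is the σ bond made in a [3,3] shift from O7.
- Stereochemistry: C10 comes from (R)-Wieland–Miescher ketone; C5 from hydrogenation anti to the angular methyl; the temporary C7 carbinol from SeO2 hydroxylation on the face anti to that methyl; C9 from suprafacial 1,3-transfer from C7 in the key step.

Key step: step 13

Remarks on the chemistry: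
- Locants C1–C12 are those of the drimane carbon skeleton and serve only as a numbering aid (ring A = C1–C5, C10; ring B = C5–C10; C11 = the OCH2 carbon on C9; C12 = the methyl on C8). Configurations are given by CIP descriptors and by the SMILES.
- Compounds 1, 13 and 14 are taken to be catalogue compounds.
- C11 of compounds 19 and 20 should form as an epimer mixture. It becomes CH2 in step 14, so it is left open in their SMILES.

**Route**

Step 1
Reactants: 1 (R)-Wieland–Miescher ketone
Product: 2 (4aR,5R)-5-hydroxy-4a-methyl-4,4a,5,6,7,8-hexahydronaphthalen-2(3H)-one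
Conditions: NaBH4 (0.3 equiv), EtOH, −10 °C
Reagents that add atoms: none
Why: Chemoselective borohydride reduction: the saturated C9 ketone is more electrophilic than the conjugated C3 carbonyl, and hydride should add anti to the angular methyl to give the 9-OH cis to it (a centre that is re-oxidised in step 6).

Step 2
Reactants: 2 (4aR,5R)-5-hydroxy-4a-methyl-4,4a,5,6,7,8-hexahydronaphthalen-2(3H)-one
Product: 3 (4aR,5R)-4a-methyl-5-(triethylsilyloxy)-4,4a,5,6,7,8-hexahydronaphthalen-2(3H)-one
Conditions: Et3SiCl, imidazole, DMF, 0 °C → rt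
Reagents that add atoms: chlorotriethylsilane, CC[Si](Cl)(CC)CC
Why: Standard silyl ether formation masks the hydroxyl against alkoxide and MeI in step 3 and stays acid-labile for step 5.

Step 3
Reactants: 3 (4aR,5R)-4a-methyl-5-(triethylsilyloxy)-4,4a,5,6,7,8-hexahydronaphthalen-2(3H)-one
Product: 4 (4aR,5R)-1,1,4a-trimethyl-5-(triethylsilyloxy)-3,4,4a,5,6,7-hexahydronaphthalen-2(1H)-one
Conditions: KOtBu (3 equiv), MeI (excess), t-BuOH/THF, 0 °C → rt
Reagents that add atoms: iodomethane, CI
Why: Deconjugative double α-methylation of the enone through its extended dienolate places both methyls on C4 and moves the alkene to C5=C6.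

Step 4
Reactants: 4 (4aR,5R)-1,1,4a-trimethyl-5-(triethylsilyloxy)-3,4,4a,5,6,7-hexahydronaphthalen-2(1H)-one
Product: 5 (4aR,5R,8aS)-1,1,4a-trimethyl-5-(triethylsilyloxy)octahydronaphthalen-2(1H)-one
Conditions: H2 (4 atm), 10% Pd on carbon, EtOAc, rt
Reagents that add atoms: none
Why: Heterogeneous hydrogenation should deliver H2 to C5=C6 from the face opposite the axial C10 and C4 methyls and the C9 silyloxy group, setting H5 anti to the angular methyl (trans-fused decalin).

Step 5
Reactants: 5 (4aR,5R,8aS)-1,1,4a-trimethyl-5-(triethylsilyloxy)octahydronaphthalen-2(1H)-one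
Product: 6 (5S,9R,10R)-3,3-ethylenedioxy-11,12-dinordriman-9-ol
Conditions: HOCH2CH2OH (5 equiv), p-TsOH·H2O (cat.), benzene, reflux, Dean–Stark trap
Reagents that add atoms: ethylene glycol, OCCO
Why: Acid-catalysed dioxolane formation with azeotropic removal of water protects the C3 ketone, and the acid-labile triethylsilyl ether should be cleaved by the excess diol under the same conditions.

Step 6
Reactants: 6 (5S,9R,10R)-3,3-ethylenedioxy-11,12-dinordriman-9-ol
Product: 7 (5R,10R)-3,3-ethylenedioxy-11,12-dinordriman-9-one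
Conditions: (n-Pr4N)RuO4 (5 mol%), N-methylmorpholine N-oxide, 4 Å molecular sieves, CH2Cl2, rt
Reagents that add atoms: none
Why: Ley–Griffith oxidation converts the hindered secondary alcohol into the C9 ketone under neutral conditions that leave the dioxolane intact.

Step 7
Reactants: 7 (5R,10R)-3,3-ethylenedioxy-11,12-dinordriman-9-one
Product: 8 (E)-2,4,6-triisopropylbenzenesulfonylhydrazone of ketone 7 (5S,10R)
Conditions: 2,4,6-(i-Pr)3C6H2SO2NHNH2, pyridinium p-toluenesulfonate (cat.), 4 Å molecular sieves, THF, 45 °C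
Reagents that add atoms: 2,4,6-triisopropylbenzenesulfonohydrazide, CC(C)c1cc(C(C)C)c(S(=O)(=O)NN)c(C(C)C)c1
Why: Condensation should give the arenesulfonylhydrazone with the N–N bond turned away from the quaternary C10, that is syn to C8 as the Shapiro reaction requires; the triisopropylaryl group suppresses ortho-lithiation in step 8.

Step 8
Reactants: 8 (E)-2,4,6-triisopropylbenzenesulfonylhydrazone of ketone 7
Product: 11 (5S,10S)-3,3-ethylenedioxy-11-nordrim-8-ene, via C8-methylated sulfonylhydrazone 9 (not isolated), via C9 vinyllithium 10 (not isolated)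
Conditions: n-BuLi (2.2 equiv), THF, −78 °C; MeI (1.0 equiv), −78 → −50 °C; n-BuLi (1.3 equiv), −78 → 0 °C; then H2O
Reagents that add atoms: iodomethane, CI
Why: Shapiro reaction with α-alkylation in the same flask: C8 carries the only α-hydrogens, so the hydrazone dianion forms there and is methylated (C12), a further deprotonation at C8 expels sulfinate and N2 to give the C9 vinyllithium, and protonation leaves the C8=C9 alkene with hydrogen on C9.

Step 9
Reactants: 11 (5S,10S)-3,3-ethylenedioxy-11-nordrim-8-ene
Product: 12 (5S,7S,10S)-3,3-ethylenedioxy-11-nordrim-8-en-7-ol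
Conditions: SeO2 (0.5 equiv), t-BuOOH (2 equiv), CH2Cl2, rt
Reagents that add atoms: selenium dioxide, O=[Se]=O; tert-butyl hydroperoxide, CC(C)(C)OO
Why: SeO2 allylic hydroxylation (ene reaction, then [2,3]-sigmatropic shift): selenium should add to C9 on the face anti to the C10 methyl while removing the pseudoaxial H7 on that face, and the suprafacial [2,3] shift returns the alkene to C8=C9 and places oxygen on C7 on the same face (7S, pseudoaxial), the ring CH2 being oxidised in preference to the C12 methyl.

Step 10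
Reactants: 13 umbelliferone (7-hydroxy-2H-chromen-2-one); 14 tert-butyl bromoacetate
Product: 15 tert-butyl [(2-oxo-2H-chromen-7-yl)oxy]acetate
Conditions: K2CO3, acetone, reflux
Reagents that add atoms: none
Why: Williamson ether synthesis: the acidic phenol is alkylated by the α-bromo ester under carbonate conditions that do not open the lactone.

Step 11
Reactants: 15 tert-butyl [(2-oxo-2H-chromen-7-yl)oxy]acetate
Product: 16 [(2-oxo-2H-chromen-7-yl)oxy]acetic acid
Conditions: CF3CO2H/CH2Cl2 (1:2), rt
Reagents that add atoms: none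
Why: Acidolysis of the tert-butyl ester (loss of isobutene) frees the acid without the aqueous base that would open the coumarin lactone.

Step 12
Reactants: 12 (5S,7S,10S)-3,3-ethylenedioxy-11-nordrim-8-en-7-ol; 16 [(2-oxo-2H-chromen-7-yl)oxy]acetic acid
Product: 17 (5S,7S,10S)-3,3-ethylenedioxy-11-nordrim-8-en-7-yl [(2-oxo-2H-chromen-7-yl)oxy]acetate
Conditions: DCC, DMAP (cat.), CH2Cl2/DMF, 0 °C → rt
Reagents that add atoms: none
Why: Steglich esterification acylates the C7 hydroxyl without touching the C7–O bond, so the pseudoaxial 7S configuration is retained in the ester.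

Step 13
Reactants: 17 (5S,7S,10S)-3,3-ethylenedioxy-11-nordrim-8-en-7-yl [(2-oxo-2H-chromen-7-yl)oxy]acetate
Product: 20 2-[(5S,9S,10R)-3,3-ethylenedioxy-11-nordrim-7-en-9-yl]-2-[(2-oxo-2H-chromen-7-yl)oxy]acetic acid, via silyl ketene acetal 18 (not isolated), via trimethylsilyl ester 19 (not isolated)
Conditions: Me3SiCl/Et3N (premixed, 3 equiv), THF, −78 °C; LiN(SiMe3)2 (1.5 equiv), −78 °C → rt, then 60 °C; aq. citric acid work-up
Reagents that add atoms: none
Why: LiN(SiMe3)2 removes a proton from the OCH2 group of the aryloxyacetate in the presence of Me3SiCl, and the silyl ketene acetal 18 undergoes a concerted suprafacial [3,3]-sigmatropic shift over the C7–C8=C9 allyl unit of ring B, breaking C7–O and forming C9–C11 together with the C7=C8 double bond; aqueous acid then hydrolyses silyl ester 19. The closest known reaction type is the Ireland–Claisen rearrangement of alkoxyacetate (glycolate) esters of cyclic allylic alcohols. No ring of the product is closed; only the transient six-membered transition state (boat or chair) forms. The new stereocentre C9 is controlled by C7: the trans ring fusion locks ring B in one half-chair in which the C7–O bond is pseudoaxial on the face of H5, so C11 is delivered to that same face of C9, anti to the C10 methyl, giving the axial C9–C11 bond (9S), while C11 itself forms as an epimer mixture that disappears in step 14. The step needs the alkene to end at C7=C8 only, which the pericyclic mechanism secures (no C8 cation, hence no exocyclic or tetrasubstituted isomer and no attack on the coumarin ring), and it needs the enolate to be silylated faster than it fragments or adds to the coumarin lactone, which the Me3SiCl present in the flask and the hindered amide base should secure; the C3 ketone is masked as the dioxolane.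

Step 14
Reactants: 20 2-[(5S,9S,10R)-3,3-ethylenedioxy-11-nordrim-7-en-9-yl]-2-[(2-oxo-2H-chromen-7-yl)oxy]acetic acid
Product: 21 7-{[(5S,9S,10R)-3,3-ethylenedioxydrim-7-en-11-yl]oxy}-2H-chromen-2-one
Conditions: 9-mesityl-10-methylacridinium tetrafluoroborate (5 mol%), bis(4-chlorophenyl) disulfide (10 mol%), 2,6-lutidine (20 mol%), ClCH2CH2Cl, 450 nm LEDs, rt, degassed
Reagents that add atoms: none
Why: Photoredox hydrodecarboxylation: the excited acridinium oxidises the carboxylate, CO2 is lost to give the oxygen-stabilised C11 radical, and hydrogen-atom transfer from the arenethiol formed in the flask turns C11 into the CH2 group, erasing its configuration without touching C9.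

Step 15
Reactants: 21 7-{[(5S,9S,10R)-3,3-ethylenedioxydrim-7-en-11-yl]oxy}-2H-chromen-2-one
Product: 22 7-{[(1S,4aS,8aR)-2,5,5,8a-tetramethyl-6-oxo-1,4,4a,5,6,7,8,8a-octahydronaphthalen-1-yl]methoxy}-2H-chromen-2-one (CNP0262399.6)
Conditions: 1 M aq. HCl/THF (1:5), rt
Reagents that add atoms: water, O
Why: Acid-catalysed ketal hydrolysis releases the C3 ketone; the trisubstituted C7=C8 alkene, the aryl alkyl ether and the lactone should be stable to dilute acid at rt.

**Compound list**

1 | (R)-Wieland–Miescher ketone, (8aR)-8a-methyl-3,4,8,8a-tetrahydronaphthalene-1,6(2H,7H)-dione | C[C@@]12CCC(=O)C=C1CCCC2=O | starting material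
2 | (4aR,5R)-5-hydroxy-4a-methyl-4,4a,5,6,7,8-hexahydronaphthalen-2(3H)-one (OH cis to the angular methyl) | O[C@@H]1CCCC2=CC(=O)CC[C@@]12C | intermediate
3 | (4aR,5R)-4a-methyl-5-(triethylsilyloxy)-4,4a,5,6,7,8-hexahydronaphthalen-2(3H)-one | CC[Si](CC)(CC)O[C@@H]1CCCC2=CC(=O)CC[C@@]12C | intermediate
4 | (4aR,5R)-1,1,4a-trimethyl-5-(triethylsilyloxy)-3,4,4a,5,6,7-hexahydronaphthalen-2(1H)-one | CC[Si](CC)(CC)O[C@@H]1CCC=C2C(C)(C)C(=O)CC[C@@]12C | intermediate
5 | (4aR,5R,8aS)-1,1,4a-trimethyl-5-(triethylsilyloxy)octahydronaphthalen-2(1H)-one (trans-fused) | CC[Si](CC)(CC)O[C@@H]1CCC[C@@H]2C(C)(C)C(=O)CC[C@@]12C | intermediate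
6 | (5S,9R,10R)-3,3-ethylenedioxy-11,12-dinordriman-9-ol | O[C@@H]1CCC[C@@H]2C(C)(C)C3(OCCO3)CC[C@@]12C | intermediate
7 | (5R,10R)-3,3-ethylenedioxy-11,12-dinordriman-9-one | O=C1CCC[C@@H]2C(C)(C)C3(OCCO3)CC[C@@]12C | intermediate
8 | (E)-2,4,6-triisopropylbenzenesulfonylhydrazone of ketone 7 (5S,10R) | CC(C)c1cc(C(C)C)c(S(=O)(=O)N/N=C2\CCC[C@@H]3C(C)(C)C4(OCCO4)CC[C@@]23C)c(C(C)C)c1 | intermediate
9 | C8-methylated sulfonylhydrazone (5S,8S,10R; methyl anti to the C10 methyl; N-lithio salt in the flask, not isolated) | CC(C)c1cc(C(C)C)c(S(=O)(=O)N/N=C2\[C@@H](C)CC[C@@H]3C(C)(C)C4(OCCO4)CC[C@@]23C)c(C(C)C)c1 | intermediate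
10 | C9 vinyllithium, (5S,10R)-3,3-ethylenedioxy-11-nordrim-8-en-9-yllithium (not isolated) | [Li]C1=C(C)CC[C@@H]2C(C)(C)C3(OCCO3)CC[C@@]12C | intermediate
11 | (5S,10S)-3,3-ethylenedioxy-11-nordrim-8-ene | C1=C(C)CC[C@@H]2C(C)(C)C3(OCCO3)CC[C@@]12C | intermediate
12 | (5S,7S,10S)-3,3-ethylenedioxy-11-nordrim-8-en-7-ol (OH pseudoaxial, on the face of H5) | C1=C(C)[C@@H](O)C[C@@H]2C(C)(C)C3(OCCO3)CC[C@@]12C | intermediate
13 | umbelliferone, 7-hydroxy-2H-chromen-2-one | Oc1ccc2ccc(=O)oc2c1 | starting material
14 | tert-butyl bromoacetate | CC(C)(C)OC(=O)CBr | starting material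
15 | tert-butyl [(2-oxo-2H-chromen-7-yl)oxy]acetate | CC(C)(C)OC(=O)COc1ccc2ccc(=O)oc2c1 | intermediate
16 | [(2-oxo-2H-chromen-7-yl)oxy]acetic acid | OC(=O)COc1ccc2ccc(=O)oc2c1 | intermediate
17 | (5S,7S,10S)-3,3-ethylenedioxy-11-nordrim-8-en-7-yl [(2-oxo-2H-chromen-7-yl)oxy]acetate | C1=C(C)[C@@H](OC(=O)COc3ccc4ccc(=O)oc4c3)C[C@@H]2C(C)(C)C5(OCCO5)CC[C@@]12C | intermediate
18 | (Z)-trimethylsilyl ketene acetal of ester 17 (not isolated; geometry of no consequence) | C1=C(C)[C@@H](O\C(O[Si](C)(C)C)=C\Oc3ccc4ccc(=O)oc4c3)C[C@@H]2C(C)(C)C5(OCCO5)CC[C@@]12C | intermediate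
19 | trimethylsilyl ester of acid 20 (not isolated; C11 epimers) | CC1=CC[C@@H]2C(C)(C)C3(OCCO3)CC[C@@]2(C)[C@H]1C(Oc4ccc5ccc(=O)oc5c4)C(=O)O[Si](C)(C)C | intermediate
20 | 2-[(5S,9S,10R)-3,3-ethylenedioxy-11-nordrim-7-en-9-yl]-2-[(2-oxo-2H-chromen-7-yl)oxy]acetic acid (C11 epimers) | CC1=CC[C@@H]2C(C)(C)C3(OCCO3)CC[C@@]2(C)[C@H]1C(Oc4ccc5ccc(=O)oc5c4)C(=O)O | intermediate
21 | 7-{[(5S,9S,10R)-3,3-ethylenedioxydrim-7-en-11-yl]oxy}-2H-chromen-2-one | CC1=CC[C@@H]2C(C)(C)C3(OCCO3)CC[C@@]2(C)[C@H]1COc4ccc5ccc(=O)oc5c4 | intermediate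
22 | 7-{[(1S,4aS,8aR)-2,5,5,8a-tetramethyl-6-oxo-1,4,4a,5,6,7,8,8a-octahydronaphthalen-1-yl]methoxy}-2H-chromen-2-one, (5S,9S,10R) in drimane locants | CC1=CC[C@@H]2C(C)(C)C(=O)CC[C@@]2(C)[C@H]1COc1ccc2ccc(=O)oc2c1 | target

**Step count and risks**

Total step count: 15. Longest linear sequence: 13 steps (steps 1–9 and 12–15 from compound 1); acid 16 is made in 2 steps (10 and 11).

The three steps most likely to fail:

1. Step 9. The ene step may take hydrogen from the C12 methyl in place of the ring CH2 at C7, selenium may add only slowly at the hindered C9, or the allylic alcohol may be oxidised on to the enone. The fallback sets out from alkene 11 and comes back at ester 17. The ring allylic CH2 would be oxidised with CrO3·3,5-dimethylpyrazole (CH2Cl2, −20 °C) to (5S,10S)-3,3-ethylenedioxy-11-nordrim-8-en-7-one F1. A Luche reduction (NaBH4, CeCl3·7H2O, MeOH, −40 °C; axial hydride delivery on the face of H5) should give the pseudoequatorial (5S,7R,10S)-3,3-ethylenedioxy-11-nordrim-8-en-7-ol F2. A Mitsunobu esterification with acid 16 (PPh3, DIAD, toluene/THF, 0 °C) would invert C7 and give ester 17 directly.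

2. Step 13. The [3,3] shift must form a bond at C9 next to the quaternary C10; if it is slow, the enolate or ketene acetal may decompose (loss of ketene, desilylation), or the amide base may attack the coumarin lactone. The fallback sets out from alcohol 12 and comes back at ketal 21, with the coumarin introduced after the C9–C11 bond. Alkylation of 12 (KH, Bu3SnCH2I, THF, 0 °C → rt) would give tributyl({[(5S,7S,10S)-3,3-ethylenedioxy-11-nordrim-8-en-7-yl]oxy}methyl)stannane F3. Tin–lithium exchange (n-BuLi, THF, −78 → 0 °C) and [2,3]-Wittig–Still rearrangement, with the same suprafacial transfer from the pseudoaxial O7 to C9, should give (5S,9S,10R)-3,3-ethylenedioxydrim-7-en-11-ol F4. A Mitsunobu etherification with umbelliferone 13 (PPh3, DIAD, THF) would then give 21.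

3. Step 8. The second deprotonation has to remove the tertiary C8 hydrogen of the methylated hydrazone; if it stalls, fragmentation to the vinyllithium stays incomplete. The fallback sets out from ketone 7 and comes back at alkene 11. Enolate methylation (LiN(iPr)2, THF, −78 °C; MeI) should give (5R,8S,10R)-3,3-ethylenedioxy-11-nordriman-9-one F5. Triflation of the only possible enolate (KN(SiMe3)2, PhNTf2, THF, −78 → 0 °C) would give (5S,10R)-3,3-ethylenedioxy-11-nordrim-8-en-9-yl trifluoromethanesulfonate F6. Reduction with Pd(OAc)2, PPh3, HCO2H and n-Bu3N (DMF, 60 °C) would then give 11.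

**Further compounds**

F1 | step 9 | (5S,10S)-3,3-ethylenedioxy-11-nordrim-8-en-7-one | C1=C(C)C(=O)C[C@@H]2C(C)(C)C3(OCCO3)CC[C@@]12C
F2 | step 9 | (5S,7R,10S)-3,3-ethylenedioxy-11-nordrim-8-en-7-ol | C1=C(C)[C@H](O)C[C@@H]2C(C)(C)C3(OCCO3)CC[C@@]12C
F3 | step 13 | tributyl({[(5S,7S,10S)-3,3-ethylenedioxy-11-nordrim-8-en-7-yl]oxy}methyl)stannane | C1=C(C)[C@@H](OC[Sn](CCCC)(CCCC)CCCC)C[C@@H]2C(C)(C)C3(OCCO3)CC[C@@]12C
F4 | step 13 | (5S,9S,10R)-3,3-ethylenedioxydrim-7-en-11-ol | CC1=CC[C@@H]2C(C)(C)C3(OCCO3)CC[C@@]2(C)[C@H]1CO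
F5 | step 8 | (5R,8S,10R)-3,3-ethylenedioxy-11-nordriman-9-one | O=C1[C@@H](C)CC[C@@H]2C(C)(C)C3(OCCO3)CC[C@@]12C
F6 | step 8 | (5S,10R)-3,3-ethylenedioxy-11-nordrim-8-en-9-yl trifluoromethanesulfonate | FC(F)(F)S(=O)(=O)OC1=C(C)CC[C@@H]2C(C)(C)C3(OCCO3)CC[C@@]12C
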